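**Retrosynthetic overview**

- Last bond: the C(sp3)–C(sp2) bond between the ethylene linker and ring C (cyclohexene), by B-alkyl Suzuki coupling of a vinyl-bearing oxepane–cyclohexane (rings A/B) with a tetrasubstituted cyclohexenyl triflate; silyl groups are removed in the same flask.
- Ring C is the carbocycle of 2-methylresorcinol. Hydrogenative dearomatisation and C-allylation in one flask give a mirror-symmetric 2,2-disubstituted cyclohexane-1,3-dione. One enantioselective carbonyl reduction then breaks the symmetry and sets both ring-C stereocentres (key events).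
- Ring C is finished by cross-metathesis (side chain), α-methylation and enol triflation.
- Rings A and B form in one cascade from an acyclic Shi bis-epoxide: terminal epoxide → epoxonium (oxepane, ring A) → capture by a silyl dienol ether (cyclohexanone, ring B, with a vinyl handle). MeCeCl2 then sets the tertiary carbinol.
- Ring order: ring C (from the arene) in one branch; ring A then ring B in the other; fragment union last.

Assumption: the D-fructose-derived Shi ketone and (S)-Me-CBS follow their usual selectivity models; reagents written over the arrow are bought and carry no number (numbered starting materials: 1, 9, 10).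

**Route**

Step 1
Reactants: 1 2-methylresorcinol
Product: 3 2-methyl-2-(prop-2-en-1-yl)cyclohexane-1,3-dione, via sodium 2-methylcyclohexane-1,3-dionate 2 (not isolated)
Conditions: H2 (70 bar), Raney Ni, NaOH (1.1 equiv), H2O, 50 °C; filter; allyl bromide (1.5 equiv), Bu4NI (5 mol %), rt to 40 °C
Reagents that add atoms: allyl bromide (C=CCBr)
Why: Under base the resorcinol is hydrogenated through its keto tautomer and the reduction stops at the delocalized 1,3-dionate 2 (partial arene hydrogenation, the way dihydroresorcinol is made), and this enolate is C-allylated in the same aqueous solution (enolate alkylation, with any O-allyl enol ether funnelled to 3 by Claisen rearrangement on warming), so the aromatic ring becomes an achiral, mirror-symmetric quaternary dione with no stereocentre yet.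

Step 2
Reactants: 3 2-methyl-2-(prop-2-en-1-yl)cyclohexane-1,3-dione
Product: 4 (2R,3R)-3-hydroxy-2-methyl-2-(prop-2-en-1-yl)cyclohexan-1-one
Conditions: (S)-2-methyl-CBS-oxazaborolidine (30 mol %), catecholborane (1.2 equiv), toluene, −78 to −40 °C; aq. NaOH work-up
Reagents that add atoms: none
Why: Corey–Bakshi–Shibata reduction used as an enantioselective desymmetrization: the (S)-catalyst binds a carbonyl with the quaternary carbon as the large group and delivers hydride to give the (R)-carbinol, and of the two enantiotopic carbonyls it reduces the one in which this face lies anti to the bulkier allyl arm, so one hydride transfer sets the carbinol (3R) and thereby the quaternary centre (2R) with OH cis to allyl, while the remaining, more hindered ketone is not reduced at low temperature.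

Step 3
Reactants: 4 (2R,3R)-3-hydroxy-2-methyl-2-(prop-2-en-1-yl)cyclohexan-1-one
Product: 5 (2R,3R)-3-hydroxy-2-[(2E)-4-hydroxy-4-methylpent-2-en-1-yl]-2-methylcyclohexan-1-one
Conditions: 2-methylbut-3-en-2-ol (10 equiv), second-generation Hoveyda–Grubbs catalyst RuCl2(H2IMes)(=CH-C6H4-2-OiPr) (3 mol %), CH2Cl2, 40 °C
Reagents that add atoms: 2-methylbut-3-en-2-ol (C=CC(C)(C)O)
Why: Olefin cross-metathesis of the unhindered terminal allyl group with an excess of the slowly homodimerizing tertiary allylic alcohol gives the cross product as the thermodynamically favoured E-alkene, and the ruthenium carbene tolerates the free hydroxyls and the ketone, with no stereocentre touched.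

Step 4
Reactants: 5 (2R,3R)-3-hydroxy-2-[(2E)-4-hydroxy-4-methylpent-2-en-1-yl]-2-methylcyclohexan-1-one
Product: 6 (2R,3R)-2-methyl-2-[(2E)-4-methyl-4-(triethylsilyloxy)pent-2-en-1-yl]-3-(triethylsilyloxy)cyclohexan-1-one
Conditions: Et3SiOTf (2.6 equiv), 2,6-lutidine (4 equiv), CH2Cl2, −78 to 0 °C
Reagents that add atoms: triethylsilyl trifluoromethanesulfonate (CC[Si](CC)(CC)OS(=O)(=O)C(F)(F)F)
Why: The silyl triflate with a hindered pyridine base silylates both the secondary and the tertiary allylic hydroxyl (silyl ether protection) under conditions that avoid retro-aldol cleavage, so that neither OH can consume base or be triflated in steps 5 and 6.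

Step 5
Reactants: 6 (2R,3R)-2-methyl-2-[(2E)-4-methyl-4-(triethylsilyloxy)pent-2-en-1-yl]-3-(triethylsilyloxy)cyclohexan-1-one
Product: 7 (2R,3R,6RS)-2,6-dimethyl-2-[(2E)-4-methyl-4-(triethylsilyloxy)pent-2-en-1-yl]-3-(triethylsilyloxy)cyclohexan-1-one
Conditions: LiN(iPr)2 (1.15 equiv), THF, −78 °C; MeI (3 equiv), DMPU, −78 to −30 °C
Reagents that add atoms: iodomethane (CI)
Why: Kinetic lithium enolate alkylation: C2 is quaternary, so deprotonation and methylation can occur only at C6, and the new C6 stereocentre (epimer mixture) is destroyed again in step 6.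

Step 6
Reactants: 7 (2R,3R,6RS)-2,6-dimethyl-2-[(2E)-4-methyl-4-(triethylsilyloxy)pent-2-en-1-yl]-3-(triethylsilyloxy)cyclohexan-1-one
Product: 8 (5R,6R)-2,6-dimethyl-6-[(2E)-4-methyl-4-(triethylsilyloxy)pent-2-en-1-yl]-5-(triethylsilyloxy)cyclohex-1-en-1-yl trifluoromethanesulfonate
Conditions: KN(SiMe3)2 (1.5 equiv), THF, −78 to 0 °C; PhNTf2 (1.4 equiv), 0 °C to rt
Reagents that add atoms: N-phenylbis(trifluoromethanesulfonimide) (O=S(=O)(N(c1ccccc1)S(=O)(=O)C(F)(F)F)C(F)(F)F)
Why: The ketone can enolize only towards C6, and O-sulfonylation of this tetrasubstituted potassium enolate (enol triflate formation, as practised on 2,2,6-trimethylcyclohexanone) fixes the methyl-bearing tetrasubstituted double bond regiospecifically and erases the C6 stereocentre.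

Step 7
Reactants: 9 geranyl bromide; 10 N-methoxy-N-methylacetamide
Product: 11 (4E)-N-methoxy-N,5,9-trimethyldeca-4,8-dienamide
Conditions: 10, LiN(iPr)2 (1.1 equiv), THF, −78 °C; then 9, −78 to 0 °C
Reagents that add atoms: none
Why: SN2 alkylation of the lithium enolate of the Weinreb acetamide by the primary allylic bromide (amide enolate alkylation) joins the C10 chain to the future ketone carbon without touching the E-alkene.

Step 8
Reactants: 11 (4E)-N-methoxy-N,5,9-trimethyldeca-4,8-dienamide
Product: 12 N-methoxy-N-methyl-3-[(2R,3R)-3-{2-[(2R)-3,3-dimethyloxiran-2-yl]ethyl}-3-methyloxiran-2-yl]propanamide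
Conditions: D-fructose-derived Shi ketone (0.6 equiv), KHSO5 (Oxone, 3 equiv), K2CO3, Bu4NHSO4, MeCN–CH2(OMe)2 / aq. Na2B4O7–Na2EDTA buffer (pH 10.5), 0 °C
Reagents that add atoms: potassium peroxymonosulfate ([K+].[O-]S(=O)(=O)OO)
Why: Shi asymmetric epoxidation: the chiral dioxirane generated from the ketone and KHSO5 transfers oxygen through a spiro transition state to the same face of both electron-rich trisubstituted alkenes, giving the (R,R)- and (R)-epoxides, while the amide is inert at pH 10.5.

Step 9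
Reactants: 12 N-methoxy-N-methyl-3-[(2R,3R)-3-{2-[(2R)-3,3-dimethyloxiran-2-yl]ethyl}-3-methyloxiran-2-yl]propanamide
Product: 13 1-[(2R,3R)-3-{2-[(2R)-3,3-dimethyloxiran-2-yl]ethyl}-3-methyloxiran-2-yl]hex-5-en-3-one
Conditions: allylmagnesium bromide (1.3 equiv), THF, −78 °C; AcOH/THF quench at −78 °C
Reagents that add atoms: allylmagnesium bromide (C=CC[Mg]Br)
Why: Weinreb ketone synthesis: the allyl Grignard reagent adds once to the N-methoxy-N-methylamide because the magnesium-chelated tetrahedral intermediate survives until work-up, the trisubstituted epoxides do not react at −78 °C, and the cold acidic quench keeps the β,γ-double bond out of conjugation.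

Step 10
Reactants: 13 1-[(2R,3R)-3-{2-[(2R)-3,3-dimethyloxiran-2-yl]ethyl}-3-methyloxiran-2-yl]hex-5-en-3-one
Product: 14 tert-butyl({(3Z)-1-[(2R,3R)-3-{2-[(2R)-3,3-dimethyloxiran-2-yl]ethyl}-3-methyloxiran-2-yl]hexa-3,5-dien-3-yl}oxy)dimethylsilane
Conditions: t-BuMe2SiCl (1.5 equiv), LiN(SiMe3)2 (1.2 equiv, added last), DMPU–THF, −78 °C
Reagents that add atoms: tert-butyldimethylsilyl chloride (CC(C)(C)[Si](C)(C)Cl)
Why: The CH2 flanked by the carbonyl and the vinyl group is by far the most acidic position, so LiN(SiMe3)2 with internal silyl chloride quench gives only the extended enolate and its O-silylation product, the (Z)-2-silyloxy-1,3-diene (regiodefined silyl dienol ether formation), which locks the enol double bond towards the vinyl-bearing carbon.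

Step 11
Reactants: 14 tert-butyl({(3Z)-1-[(2R,3R)-3-{2-[(2R)-3,3-dimethyloxiran-2-yl]ethyl}-3-methyloxiran-2-yl]hexa-3,5-dien-3-yl}oxy)dimethylsilane
Product: 15 (3R,5aR,6R,9aR)-6-ethenyl-2,2,5a-trimethyl-3-(trimethylsilyloxy)octahydro-1-benzoxepin-7(2H)-one
Conditions: Me3SiOTf (1.2 equiv), 2,6-di-tert-butyl-4-methylpyridine (1.5 equiv), CH2Cl2 (0.005 M), −78 °C; Et3N quench
Reagents that add atoms: trimethylsilyl trifluoromethanesulfonate (C[Si](C)(C)OS(=O)(=O)C(F)(F)F)
Why: Proposed new method: the silyl triflate silylates the terminal epoxide, the neighbouring epoxide oxygen opens it at the tertiary carbon to give a bicyclic epoxonium ion (ring A, with the (R)-carbinol carbon retained as its silyl ether), and the enol-ether carbon of the silyloxydiene then opens the epoxonium at its tertiary carbon with inversion through a chair transition state (α-attack closes ring B, whereas γ-attack would need an eight-membered ring), giving the trans-fused oxepane–cyclohexanone with the epimerizable vinyl-bearing centre equatorial; the closest known reaction type is the silyl-triflate-promoted tandem oxa-/carbacyclization of 1,5-diepoxides terminated by simple silyl enol ethers, the new element being the dienol ether terminator.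

Step 12
Reactants: 15 (3R,5aR,6R,9aR)-6-ethenyl-2,2,5a-trimethyl-3-(trimethylsilyloxy)octahydro-1-benzoxepin-7(2H)-one
Product: 16 (3R,5aR,6R,7S,9aR)-6-ethenyl-2,2,5a,7-tetramethyl-3-(trimethylsilyloxy)decahydro-1-benzoxepin-7-ol
Conditions: CeCl3 (3 equiv), MeLi (2.8 equiv), THF, −78 °C
Reagents that add atoms: methyllithium ([Li]C)
Why: Organocerium 1,2-addition: MeCeCl2 is nucleophilic but weakly basic, so it adds to the easily enolized β,γ-unsaturated ketone without deprotonation or double-bond migration, and because the axial angular methyl at C5a is syn-axial to the axial approach the methyl group enters equatorially, giving the axial tertiary alcohol (7S), cis to the angular methyl.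

Step 13
Reactants: 16 (3R,5aR,6R,7S,9aR)-6-ethenyl-2,2,5a,7-tetramethyl-3-(trimethylsilyloxy)decahydro-1-benzoxepin-7-ol; 8 (5R,6R)-2,6-dimethyl-6-[(2E)-4-methyl-4-(triethylsilyloxy)pent-2-en-1-yl]-5-(triethylsilyloxy)cyclohex-1-en-1-yl trifluoromethanesulfonate
Product: 19 target, via B-alkyl-9-BBN adduct 17 (not isolated), via tris-silyl coupling product 18 (not isolated)
Conditions: 16 (1.3 equiv), 9-BBN-H dimer (1.2 equiv), THF, rt; 3 M aq. K3PO4; 8 (1.0 equiv), PdCl2(dppf) (10 mol %), AsPh3 (10 mol %), DMF, 50 °C; then Bu4NF (6 equiv), THF, rt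
Reagents that add atoms: none
Why: B-alkyl Suzuki–Miyaura coupling followed by fluoride desilylation: 9-BBN adds anti-Markovnikov to the only monosubstituted alkene, residual B–H is destroyed by the aqueous base before 8 is added, the primary alkylborane transmetalates to the alkenylpalladium species formed by oxidative addition of the tetrasubstituted triflate (a coupling proven on 2,6,6-trimethylcyclohexenyl triflate) and reductive elimination forms the C(sp3)–C(sp2) bond with the double bond fixed in place, after which Bu4NF removes the three silyl groups, no stereocentre being involved in either event.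

**Compound list**

1 | 2-methylresorcinol (2-methylbenzene-1,3-diol) | Cc1c(O)cccc1O | starting material
2 | sodium 2-methylcyclohexane-1,3-dionate (enolate of 2-methylcyclohexane-1,3-dione) | [Na+].CC1=C([O-])CCCC1=O | intermediate
3 | 2-methyl-2-(prop-2-en-1-yl)cyclohexane-1,3-dione | C=CCC1(C)C(=O)CCCC1=O | intermediate
4 | (2R,3R)-3-hydroxy-2-methyl-2-(prop-2-en-1-yl)cyclohexan-1-one (OH cis to allyl) | C=CC[C@@]1(C)C(=O)CCC[C@H]1O | intermediate
5 | (2R,3R)-3-hydroxy-2-[(2E)-4-hydroxy-4-methylpent-2-en-1-yl]-2-methylcyclohexan-1-one | CC(C)(O)/C=C/C[C@@]1(C)C(=O)CCC[C@H]1O | intermediate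
6 | (2R,3R)-2-methyl-2-[(2E)-4-methyl-4-(triethylsilyloxy)pent-2-en-1-yl]-3-(triethylsilyloxy)cyclohexan-1-one | CC(C)(O[Si](CC)(CC)CC)/C=C/C[C@@]1(C)C(=O)CCC[C@H]1O[Si](CC)(CC)CC | intermediate
7 | (2R,3R,6RS)-2,6-dimethyl-2-[(2E)-4-methyl-4-(triethylsilyloxy)pent-2-en-1-yl]-3-(triethylsilyloxy)cyclohexan-1-one (C6 epimers) | CC(C)(O[Si](CC)(CC)CC)/C=C/C[C@@]1(C)C(=O)C(C)CC[C@H]1O[Si](CC)(CC)CC | intermediate
8 | (5R,6R)-2,6-dimethyl-6-[(2E)-4-methyl-4-(triethylsilyloxy)pent-2-en-1-yl]-5-(triethylsilyloxy)cyclohex-1-en-1-yl trifluoromethanesulfonate | CC(C)(O[Si](CC)(CC)CC)/C=C/C[C@@]1(C)C(OS(=O)(=O)C(F)(F)F)=C(C)CC[C@H]1O[Si](CC)(CC)CC | intermediate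
9 | geranyl bromide ((2E)-1-bromo-3,7-dimethylocta-2,6-diene) | CC(C)=CCC/C(C)=C/CBr | starting material
10 | N-methoxy-N-methylacetamide | CC(=O)N(C)OC | starting material
11 | (4E)-N-methoxy-N,5,9-trimethyldeca-4,8-dienamide | CC(C)=CCC/C(C)=C/CCC(=O)N(C)OC | intermediate
12 | N-methoxy-N-methyl-3-[(2R,3R)-3-{2-[(2R)-3,3-dimethyloxiran-2-yl]ethyl}-3-methyloxiran-2-yl]propanamide | CON(C)C(=O)CC[C@H]1O[C@]1(C)CC[C@H]1OC1(C)C | intermediate
13 | 1-[(2R,3R)-3-{2-[(2R)-3,3-dimethyloxiran-2-yl]ethyl}-3-methyloxiran-2-yl]hex-5-en-3-one | C=CCC(=O)CC[C@H]1O[C@]1(C)CC[C@H]1OC1(C)C | intermediate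
14 | tert-butyl({(3Z)-1-[(2R,3R)-3-{2-[(2R)-3,3-dimethyloxiran-2-yl]ethyl}-3-methyloxiran-2-yl]hexa-3,5-dien-3-yl}oxy)dimethylsilane | C=C/C=C(\O[Si](C)(C)C(C)(C)C)CC[C@H]1O[C@]1(C)CC[C@H]1OC1(C)C | intermediate
15 | (3R,5aR,6R,9aR)-6-ethenyl-2,2,5a-trimethyl-3-(trimethylsilyloxy)octahydro-1-benzoxepin-7(2H)-one (trans ring fusion, vinyl equatorial) | C=C[C@@H]1[C@@]2(C)CC[C@@H](O[Si](C)(C)C)C(C)(C)O[C@@H]2CCC1=O | intermediate
16 | (3R,5aR,6R,7S,9aR)-6-ethenyl-2,2,5a,7-tetramethyl-3-(trimethylsilyloxy)decahydro-1-benzoxepin-7-ol | C=C[C@@H]1[C@@]2(C)CC[C@@H](O[Si](C)(C)C)C(C)(C)O[C@@H]2CC[C@]1(C)O | intermediate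
17 | 9-{2-[(3R,5aR,6R,7S,9aR)-7-hydroxy-2,2,5a,7-tetramethyl-3-(trimethylsilyloxy)decahydro-1-benzoxepin-6-yl]ethyl}-9-borabicyclo[3.3.1]nonane | C1CCC2CCCC1B2CC[C@@H]3[C@@]4(C)CC[C@@H](O[Si](C)(C)C)C(C)(C)O[C@@H]4CC[C@]3(C)O | intermediate
18 | (3R,5aR,6R,7S,9aR)-6-{2-[(5R,6S)-2,6-dimethyl-6-[(2E)-4-methyl-4-(triethylsilyloxy)pent-2-en-1-yl]-5-(triethylsilyloxy)cyclohex-1-en-1-yl]ethyl}-2,2,5a,7-tetramethyl-3-(trimethylsilyloxy)decahydro-1-benzoxepin-7-ol | CC1=C(CC[C@@H]2[C@@]3(C)CC[C@@H](O[Si](C)(C)C)C(C)(C)O[C@@H]3CC[C@]2(C)O)[C@](C)(C/C=C/C(C)(C)O[Si](CC)(CC)CC)[C@H](O[Si](CC)(CC)CC)CC1 | intermediate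
19 | (3R,5aR,6R,7S,9aR)-6-{2-[(5R,6S)-5-hydroxy-6-[(2E)-4-hydroxy-4-methylpent-2-en-1-yl]-2,6-dimethylcyclohex-1-en-1-yl]ethyl}-2,2,5a,7-tetramethyldecahydro-1-benzoxepine-3,7-diol | CC1=C(CC[C@@H]2[C@@]3(C)CC[C@@H](O)C(C)(C)O[C@@H]3CC[C@]2(C)O)[C@](C)(C/C=C/C(C)(C)O)[C@H](O)CC1 | target

**Totals and fallbacks**

Total step count: 13. Longest linear sequence: 7 (steps 1–6 then 13, or steps 7–12 then 13).

The three steps most likely to fail:

Step 11 (cascade). The silyloxydiene may react intermolecularly through its γ-terminus, or the α-vinyl ketone 15 may isomerize to the conjugated enone. The fallback changes the order of events and sets out from 14 (together with 8). 9-BBN hydroborates the terminal vinyl group of 14 to the B-alkyl-9-BBN derivative F3. This is coupled with triflate 8 (PdCl2(dppf), AsPh3, Cs2CO3, DMF with 2 equiv of H2O, rt) to give the simple tert-butyldimethylsilyl enol ether F4, which already carries ring C. The same Me3SiOTf cascade then ends on an ordinary silyl enol ether, the established terminator, and gives the saturated α-alkyl ketone F5, which cannot conjugate. MeLi/CeCl3 converts F5 into 18, where the route is rejoined at the Bu4NF stage of step 13.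

Step 2 (desymmetrization). The oxazaborolidine may discriminate poorly between the methyl and allyl arms, giving low d.r. or e.e. The fallback replaces catalytic desymmetrization by kinetic resolution and sets out from 3. LiAlH(OtBu)3 (THF, −78 °C) gives the racemic cis-ketol F1 (hydride anti to the larger arm). Burkholderia cepacia lipase with vinyl acetate acylates the (3R) enantiomer, for which the quaternary carbon is the large group, to the (1R,2R)-acetate F2. F2 is separated from unreacted (2S,3S)-alcohol, and hydrolysis of F2 with the same lipase in pH 7 buffer returns 4.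

Step 13 (coupling). Transmetalation of the hindered alkylborane onto the hindered tetrasubstituted alkenylpalladium may stall. The fallback replaces the two-electron coupling by a radical cross-electrophile coupling and sets out from 16. Hydroboration with 9-BBN (via 17) and NaBO3 oxidation give the primary alcohol F6. I2, PPh3 and imidazole give the primary iodide F7, with the tertiary OH untouched. Nickel-catalysed reductive coupling of F7 with 8 (NiBr2(dme), 4,4'-di-tert-butyl-2,2'-bipyridine, Mn, DMA, rt), in which the alkyl radical is captured by the alkenylnickel species, gives 18, where the route is rejoined at the Bu4NF stage of step 13.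

**Further compounds**

F1 | step 2 | racemic (2R*,3R*)-3-hydroxy-2-methyl-2-(prop-2-en-1-yl)cyclohexan-1-one (OH cis to allyl) | C=CC[C@@]1(C)C(=O)CCC[C@H]1O.C=CC[C@]1(C)C(=O)CCC[C@@H]1O
F2 | step 2 | (1R,2R)-2-methyl-3-oxo-2-(prop-2-en-1-yl)cyclohexyl acetate | C=CC[C@@]1(C)C(=O)CCC[C@H]1OC(C)=O
F3 | step 11 | 9-{(3Z)-4-[(tert-butyldimethylsilyl)oxy]-6-[(2R,3R)-3-{2-[(2R)-3,3-dimethyloxiran-2-yl]ethyl}-3-methyloxiran-2-yl]hex-3-en-1-yl}-9-borabicyclo[3.3.1]nonane | C1CCC2CCCC1B2CC/C=C(\O[Si](C)(C)C(C)(C)C)CC[C@H]3O[C@]3(C)CC[C@H]3OC3(C)C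
F4 | step 11 | tert-butyl({(3Z)-6-[(5R,6S)-2,6-dimethyl-6-[(2E)-4-methyl-4-(triethylsilyloxy)pent-2-en-1-yl]-5-(triethylsilyloxy)cyclohex-1-en-1-yl]-1-[(2R,3R)-3-{2-[(2R)-3,3-dimethyloxiran-2-yl]ethyl}-3-methyloxiran-2-yl]hex-3-en-3-yl}oxy)dimethylsilane | CC1=C(CC/C=C(\O[Si](C)(C)C(C)(C)C)CC[C@H]2O[C@]2(C)CC[C@H]2OC2(C)C)[C@](C)(C/C=C/C(C)(C)O[Si](CC)(CC)CC)[C@H](O[Si](CC)(CC)CC)CC1
F5 | step 11 | (3R,5aR,6R,9aR)-6-{2-[(5R,6S)-2,6-dimethyl-6-[(2E)-4-methyl-4-(triethylsilyloxy)pent-2-en-1-yl]-5-(triethylsilyloxy)cyclohex-1-en-1-yl]ethyl}-2,2,5a-trimethyl-3-(trimethylsilyloxy)octahydro-1-benzoxepin-7(2H)-one | CC1=C(CC[C@@H]2[C@@]3(C)CC[C@@H](O[Si](C)(C)C)C(C)(C)O[C@@H]3CCC2=O)[C@](C)(C/C=C/C(C)(C)O[Si](CC)(CC)CC)[C@H](O[Si](CC)(CC)CC)CC1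
F6 | step 13 | (3R,5aR,6R,7S,9aR)-6-(2-hydroxyethyl)-2,2,5a,7-tetramethyl-3-(trimethylsilyloxy)decahydro-1-benzoxepin-7-ol | OCC[C@@H]1[C@@]2(C)CC[C@@H](O[Si](C)(C)C)C(C)(C)O[C@@H]2CC[C@]1(C)O
F7 | step 13 | (3R,5aR,6R,7S,9aR)-6-(2-iodoethyl)-2,2,5a,7-tetramethyl-3-(trimethylsilyloxy)decahydro-1-benzoxepin-7-ol | ICC[C@@H]1[C@@]2(C)CC[C@@H](O[Si](C)(C)C)C(C)(C)O[C@@H]2CC[C@]1(C)O
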